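**Plan**
- Retrosynthesis cuts, in order: the C15–O ester (ferulic acid), the C7=C8 bond of ring B (ring closure), C6–C7 (B-alkyl cross-coupling), C9–C10 ([3,3] shift) and the ester C–O bond that joins the two halves.
- Forward: ring A comes first, from ketoisophorone, as allylic alcohol 7. The C8–C15 acid 14 comes from (R)-citronellol. Esterification and Ireland–Claisen rearrangement form C9–C10; then C2 inversion, C6–C7 coupling, C8 methyl ketone, closure of ring B, desilylation and feruloylation.
- Enabling feature: ring B is a cyclohexene whose only unsaturation is C7=C8, with the C17 methyl on C8. A C8 methyl ketone (on C9) and a C7=CMe2 olefin (on C6), held trans-diequatorial at C10 and C5 of the ring A chair, can exchange partners to give exactly this alkene and acetone.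
- Stereochemistry: C13 from (R)-citronellol; C2 from catalyst-controlled transfer hydrogenation; C10 and C9 from the Ireland–Claisen step (bond formed anti to the C2 silyloxy group, chair transition state, Z ketene acetal); C2 then inverted by Mitsunobu lactonisation; C5 from α-face hydroboration of the C5=C6 methylidene.

Key step: step 16

Remark: labdane numbering (C1–C20) and the α/β face labels of the target are used for every intermediate; in step 1 the (R,R)-ligand is assigned by analogy with aryl and alkenyl ketones, and the mirror-image ligand would be used if the sense of induction proved opposite.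

Step 1
Reactants: 1 ketoisophorone (2,6,6-trimethylcyclohex-2-ene-1,4-dione)
Product: 2 (R)-phorenol [(4R)-4-hydroxy-2,6,6-trimethylcyclohex-2-en-1-one]
Conditions: RuCl(p-cymene)[(R,R)-TsDPEN] (1 mol %), HCO2H/Et3N (5:2), CH2Cl2, 25 °C
Reagents that add atoms: none
Why: Noyori-type asymmetric transfer hydrogenation should reduce only the less hindered C4 carbonyl (C1 is flanked by the gem-dimethyl carbon and the methyl-bearing alkene carbon), the chiral ligand choosing the face that gives the (R)-carbinol, which is the relay stereocentre (labdane C2, oxygen β).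

Step 2
Reactants: 2 (R)-phorenol
Product: 3 (4R)-2,6,6-trimethyl-4-(triethylsilyloxy)cyclohex-2-en-1-one
Conditions: Et3SiCl, imidazole, DMF, 0 → 25 °C
Reagents that add atoms: chlorotriethylsilane CC[Si](Cl)(CC)CC
Why: Standard silylation of an unhindered secondary alcohol; the triethylsilyl ether should survive the hydride, palladium and amide-base steps and leave with dilute acid in step 11.

Step 3
Reactants: 3 triethylsilyl ether of (R)-phorenol
Product: 5 (4S)-2,6,6-trimethyl-4-(triethylsilyloxy)cyclohex-1-en-1-yl trifluoromethanesulfonate, via lithium enolate 4 (not isolated)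
Conditions: LiBH(s-Bu)3, THF, −78 °C; then PhNTf2, −78 → 0 °C
Reagents that add atoms: N-phenylbis(trifluoromethanesulfonimide) O=S(=O)(N(c1ccccc1)S(=O)(=O)C(F)(F)F)C(F)(F)F
Why: Conjugate (1,4) hydride reduction of the hindered enone by the bulky borohydride should give regiospecifically the tetrasubstituted enolate, which is O-sulfonylated (reductive enol triflate formation); no stereocentre is formed.

Step 4
Reactants: 5 enol triflate
Product: 6 methyl (4S)-2,6,6-trimethyl-4-(triethylsilyloxy)cyclohex-1-ene-1-carboxylate
Conditions: Pd(OAc)2 (5 mol %), PPh3, Et3N, CO (1 atm), MeOH/DMF, 60 °C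
Reagents that add atoms: carbon monoxide [C-]#[O+]; methanol CO
Why: Palladium-catalysed alkoxycarbonylation of an alkenyl triflate (oxidative addition to zerovalent palladium, CO insertion, methanolysis) is well known for 2,6,6-trimethylcyclohexenyl triflates and installs C6.

Step 5
Reactants: 6 methyl ester
Product: 7 [(4S)-2,6,6-trimethyl-4-(triethylsilyloxy)cyclohex-1-en-1-yl]methanol
Conditions: i-Bu2AlH, CH2Cl2, −78 → 0 °C; aq. potassium sodium tartrate
Reagents that add atoms: none
Why: 1,2-Reduction of the conjugated ester by the aluminium hydride should give the primary allylic alcohol without touching the silyl ether or the tetrasubstituted alkene.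

Step 6
Reactants: 8 (R)-citronellol
Product: 9 tert-butyl{[(3R)-3,7-dimethyloct-6-en-1-yl]oxy}diphenylsilane
Conditions: t-BuPh2SiCl, imidazole, DMF, 25 °C
Reagents that add atoms: tert-butyl(chloro)diphenylsilane CC(C)(C)[Si](Cl)(c1ccccc1)c1ccccc1
Why: Standard silyl protection; this ether should withstand ozone, Grignard formation, amide base, dilute acid and FeCl3 and leave with fluoride at the end, and C13 is taken unchanged from the chiral pool.

Step 7
Reactants: 9 silyl ether of (R)-citronellol
Product: 11 (4R)-6-(tert-butyldiphenylsilyloxy)-4-methylhexan-1-ol, via aldehyde 10 (not isolated)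
Conditions: O3, CH2Cl2/MeOH, −78 °C; Me2S; then NaBH4, 0 °C
Reagents that add atoms: ozone [O-][O+]=O
Why: Ozonolysis of the trisubstituted alkene with reductive work-up gives the aldehyde, which NaBH4 reduces in the same flask to the primary alcohol (the carbon that becomes C9).

Step 8
Reactants: 11 primary alcohol
Product: 12 {[(3R)-6-bromo-3-methylhexyl]oxy}(tert-butyl)diphenylsilane
Conditions: CBr4, PPh3, CH2Cl2, 0 °C
Reagents that add atoms: carbon tetrabromide BrC(Br)(Br)Br
Why: Appel bromination of a primary alcohol under neutral conditions, compatible with the silyl ether.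

Step 9
Reactants: 12 primary bromide
Product: 14 (5R)-7-(tert-butyldiphenylsilyloxy)-5-methylheptanoic acid, via Grignard reagent 13 (not isolated)
Conditions: Mg, THF, 40 °C; then CO2, −20 °C; 1 M HCl
Reagents that add atoms: carbon dioxide O=C=O
Why: Carboxylation of the primary Grignard reagent adds the one carbon (C8) that the Claisen acid needs.

Step 10
Reactants: 7 ring A allylic alcohol + 14 side-chain acid
Product: 15 [(4S)-2,6,6-trimethyl-4-(triethylsilyloxy)cyclohex-1-en-1-yl]methyl (5R)-7-(tert-butyldiphenylsilyloxy)-5-methylheptanoate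
Conditions: DCC, DMAP (cat.), CH2Cl2, 0 → 25 °C
Reagents that add atoms: none
Why: Steglich esterification of the hindered primary allylic alcohol joins the two halves through the very C–O bond that the rearrangement will break.

Step 11
Reactants: 15 allylic ester
Product: 18 2β-hydroxy acid (ring A with 5-methylidene and quaternary C10 carrying C9H(CO2H)–chain), via silyl ketene acetal 16 (not isolated), via trimethylsilyl ester 17 (not isolated)
Conditions: lithium diisopropylamide, Me3SiCl, THF/DMPU (3:1), −78 °C; then 25 → 60 °C; then 1 M HCl, THF, 25 °C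
Reagents that add atoms: none
Why: Ireland–Claisen rearrangement: enolisation in the presence of DMPU should give the Z silyl ketene acetal, the chair transition state then places the C11 chain equatorial and so fixes C9 relative to C10, and the C9–C10 bond should form on the ring face anti to the pseudo-equatorial C2 silyloxy group (as in 1,3-trans additions to 5-substituted cyclohexenes), which relays the C2 configuration to the quaternary C10; the acid work-up cleaves the silyl ester and the triethylsilyl ether.

Step 12
Reactants: 18 2β-hydroxy acid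
Product: 20 2α-hydroxy acid, via bridged lactone 19 (not isolated)
Conditions: PPh3, DIAD, THF (0.01 M), 0 → 25 °C; then LiOH, THF/H2O, 25 °C; 1 M HCl
Reagents that add atoms: lithium hydroxide [Li+].[OH-]
Why: Intramolecular Mitsunobu esterification: the C8 carboxylate, held on the α face by C9 and C10, should displace the activated 2β-oxygen with inversion to give the bridged δ-lactone (a retentive closure is geometrically impossible), and saponification then frees the 2α-alcohol, which is the C2 configuration of the target.

Step 13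
Reactants: 20 2α-hydroxy acid
Product: 21 2α-(tert-butyldimethylsilyloxy) acid tert-butyldimethylsilyl ester
Conditions: t-BuMe2SiOTf, 2,6-lutidine, CH2Cl2, −78 → 0 °C; used crude
Reagents that add atoms: tert-butyldimethylsilyl trifluoromethanesulfonate CC(C)(C)[Si](C)(C)OS(=O)(=O)C(F)(F)F
Why: Silylation masks the alcohol and the acid against the borane of step 14, and the equatorial 2α-silyloxy group anchors the ring A chair that has the C10 methyl axial and the C9 arm equatorial.

Step 14
Reactants: 21 bis-silyl compound
Product: 23 acid with 5β-(3-methylbut-2-enyl) group and H-5α, via alkylborane 22 (not isolated)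
Conditions: 9-BBN, THF, 60 °C; then 1-bromo-2-methylprop-1-ene, Pd(dppf)Cl2 (5 mol %), K3PO4 (aq), DMF, 60 °C
Reagents that add atoms: 1-bromo-2-methylprop-1-ene CC(C)=CBr
Why: Hydroboration followed by B-alkyl Suzuki–Miyaura coupling: the borane should add anti-Markovnikov to the methylidene from the α face, opposite the two syn-axial methyl groups at C4 and C10, which sets H-5α (C6 trans to the C9 arm), and the primary alkylborane is then coupled with the alkenyl bromide to install C7 as a trisubstituted olefin, while the aqueous base cleaves the silyl ester.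

Step 15
Reactants: 23 prenyl acid
Product: 24 C8 methyl ketone
Conditions: MeLi (4 equiv), Et2O, 0 → 25 °C; then 1 M HCl, 0 °C
Reagents that add atoms: methyllithium [Li]C
Why: Addition of methyllithium to the lithium carboxylate gives a geminal dialkoxide that releases the ketone only on hydrolysis (classical acid-to-methyl-ketone conversion), which installs C17 on C8 without enolising C9.

Step 16
Reactants: 24 C8 methyl ketone
Product: 26 (13R)-2α-(tert-butyldimethylsilyloxy)-15-(tert-butyldiphenylsilyloxy)labd-7-ene, via oxetane 25 (not isolated)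
Conditions: FeCl3 (10 mol %), ClCH2CH2Cl, 25 → 50 °C
Reagents that add atoms: none
Why: Proposed new method: FeCl3 (trivalent iron, Lewis acid) should bind the C8 ketone, the C7 end of the electron-rich trisubstituted olefin should add to C8 while the carbonyl oxygen closes on the developing tertiary centre (asynchronous [2+2]) to give oxetane 25, and Lewis-acid-assisted retro-[2+2] should then release acetone and the C7=C8 double bond. The closest known reaction type is the FeCl3-catalysed ring-closing carbonyl–olefin metathesis of ketones bearing prenyl groups, documented for aryl ketones (cyclopentenes, cyclohexenes) and for aliphatic ketones (cyclopentenes); a six-membered closure with an enolisable, α-branched methyl ketone is the extension proposed here. Ring B closes in the 6-exo mode at both partners (the carbonyl oxygen and the isopropylidene carbon stay outside the ring), and the four-membered oxetane is a temporary cis-fused ring formed by 4-exo O–C closure and opened again in the same flask. No stereocentre is created: the two oxetane centres at C7 and C8 become sp2 again, and C2, C5, C9, C10 and C13 are not involved. The step needs metathesis to win over carbonyl-ene or Prins reaction and over C9 epimerisation; the cation-stabilising isopropylidene terminus, the trans-diequatorial placement of the two arms at C5 and C10 of the ring A chair and the absence of protic acid are expected to secure this, while the position of the new alkene is fixed because C8 already carries the C17 methyl and C7 the only olefinic hydrogen.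

Step 17
Reactants: 26 bis-silyl labdene
Product: 27 (13R)-labd-7-ene-2α,15-diol
Conditions: Bu4NF, THF, 25 → 50 °C
Reagents that add atoms: none
Why: Fluoride-mediated desilylation should remove both silyl ethers in one operation, the isolated trisubstituted alkene being inert.

Step 18
Reactants: 27 diol + 28 (E)-ferulic acid
Product: 29 target, (13R)-2α-hydroxylabd-7-en-15-yl (E)-ferulate (2S,5S,9S,10S,13R)
Conditions: PPh3, DIAD, THF, 0 °C
Reagents that add atoms: none
Why: Mitsunobu esterification: the primary C15 alcohol is activated much faster than the secondary C2 alcohol, and the carboxylic acid, far more acidic than the phenol, is the pronucleophile, so the (E)-feruloyl ester should form without protecting groups and without touching a stereocentre.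

**Compound list**
1 | ketoisophorone, 2,6,6-trimethylcyclohex-2-ene-1,4-dione | CC1=CC(=O)CC(C)(C)C1=O | starting material
2 | (R)-phorenol, (4R)-4-hydroxy-2,6,6-trimethylcyclohex-2-en-1-one | O[C@H]1C=C(C)C(=O)C(C)(C)C1 | intermediate
3 | (4R)-2,6,6-trimethyl-4-(triethylsilyloxy)cyclohex-2-en-1-one | CC[Si](CC)(CC)O[C@H]1C=C(C)C(=O)C(C)(C)C1 | intermediate
4 | lithium (4S)-2,6,6-trimethyl-4-(triethylsilyloxy)cyclohex-1-en-1-olate (not isolated) | CC[Si](CC)(CC)O[C@H]1CC(C)=C(O[Li])C(C)(C)C1 | intermediate
5 | (4S)-2,6,6-trimethyl-4-(triethylsilyloxy)cyclohex-1-en-1-yl trifluoromethanesulfonate | CC[Si](CC)(CC)O[C@H]1CC(C)=C(OS(=O)(=O)C(F)(F)F)C(C)(C)C1 | intermediate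
6 | methyl (4S)-2,6,6-trimethyl-4-(triethylsilyloxy)cyclohex-1-ene-1-carboxylate | CC[Si](CC)(CC)O[C@H]1CC(C)=C(C(=O)OC)C(C)(C)C1 | intermediate
7 | [(4S)-2,6,6-trimethyl-4-(triethylsilyloxy)cyclohex-1-en-1-yl]methanol (ring A, C2 oxygen β) | CC[Si](CC)(CC)O[C@H]1CC(C)=C(CO)C(C)(C)C1 | intermediate
8 | (R)-citronellol, (3R)-3,7-dimethyloct-6-en-1-ol | OCC[C@H](C)CCC=C(C)C | starting material
9 | tert-butyl{[(3R)-3,7-dimethyloct-6-en-1-yl]oxy}diphenylsilane | CC(C)(C)[Si](OCC[C@H](C)CCC=C(C)C)(c1ccccc1)c1ccccc1 | intermediate
10 | (4R)-6-(tert-butyldiphenylsilyloxy)-4-methylhexanal (not isolated) | CC(C)(C)[Si](OCC[C@H](C)CCC=O)(c1ccccc1)c1ccccc1 | intermediate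
11 | (4R)-6-(tert-butyldiphenylsilyloxy)-4-methylhexan-1-ol | CC(C)(C)[Si](OCC[C@H](C)CCCO)(c1ccccc1)c1ccccc1 | intermediate
12 | {[(3R)-6-bromo-3-methylhexyl]oxy}(tert-butyl)diphenylsilane | CC(C)(C)[Si](OCC[C@H](C)CCCBr)(c1ccccc1)c1ccccc1 | intermediate
13 | [(4R)-6-(tert-butyldiphenylsilyloxy)-4-methylhexyl]magnesium bromide (not isolated) | CC(C)(C)[Si](OCC[C@H](C)CCC[Mg]Br)(c1ccccc1)c1ccccc1 | intermediate
14 | (5R)-7-(tert-butyldiphenylsilyloxy)-5-methylheptanoic acid | CC(C)(C)[Si](OCC[C@H](C)CCCC(=O)O)(c1ccccc1)c1ccccc1 | intermediate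
15 | [(4S)-2,6,6-trimethyl-4-(triethylsilyloxy)cyclohex-1-en-1-yl]methyl (5R)-7-(tert-butyldiphenylsilyloxy)-5-methylheptanoate | CC[Si](CC)(CC)O[C@H]1CC(C)=C(COC(=O)CCC[C@@H](C)CCO[Si](c2ccccc2)(c2ccccc2)C(C)(C)C)C(C)(C)C1 | intermediate
16 | (Z)-O-trimethylsilyl ketene acetal of 15, C11 chain cis to OSiMe3 (not isolated) | CC[Si](CC)(CC)O[C@H]1CC(C)=C(CO/C(O[Si](C)(C)C)=C/CC[C@@H](C)CCO[Si](c2ccccc2)(c2ccccc2)C(C)(C)C)C(C)(C)C1 | intermediate
17 | trimethylsilyl ester of the rearranged acid: ring A with 2β-OSiEt3, 4,4-dimethyl, 5-methylidene, 10β-methyl; C10 carries on its α side C9H(CO2SiMe3) bearing the (13R) C11–C15 chain, C9 as in the target (not isolated) | CC(C)(C)[Si](c1ccccc1)(c1ccccc1)OCC[C@H](C)CC[C@@H](C(=O)O[Si](C)(C)C)[C@@]2(C)C[C@H](O[Si](CC)(CC)CC)CC(C)(C)C2=C | intermediate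
18 | 2β-hydroxy acid: as 17 with free C8 carboxylic acid and free 2β-OH | CC(C)(C)[Si](c1ccccc1)(c1ccccc1)OCC[C@H](C)CC[C@@H](C(=O)O)[C@@]2(C)C[C@H](O)CC(C)(C)C2=C | intermediate
19 | bridged δ-lactone between C8 and the 2α-oxygen, 2-oxabicyclo[3.3.1]nonan-3-one core (not isolated) | CC(C)(C)[Si](c1ccccc1)(c1ccccc1)OCC[C@H](C)CC[C@H]2C(=O)O[C@H]3CC(C)(C)C(=C)[C@]2(C)C3 | intermediate
20 | 2α-hydroxy acid: C2 epimer of 18 | CC(C)(C)[Si](c1ccccc1)(c1ccccc1)OCC[C@H](C)CC[C@@H](C(=O)O)[C@@]2(C)C[C@@H](O)CC(C)(C)C2=C | intermediate
21 | 2α-(tert-butyldimethylsilyloxy) acid tert-butyldimethylsilyl ester | CC(C)(C)[Si](c1ccccc1)(c1ccccc1)OCC[C@H](C)CC[C@@H](C(=O)O[Si](C)(C)C(C)(C)C)[C@@]2(C)C[C@@H](O[Si](C)(C)C(C)(C)C)CC(C)(C)C2=C | intermediate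
22 | B-alkyl-9-borabicyclo[3.3.1]nonane at C6, H-5α (not isolated) | CC(C)(C)[Si](c1ccccc1)(c1ccccc1)OCC[C@H](C)CC[C@@H](C(=O)O[Si](C)(C)C(C)(C)C)[C@@]2(C)C[C@@H](O[Si](C)(C)C(C)(C)C)CC(C)(C)[C@@H]2CB2C3CCCC2CCC3 | intermediate
23 | acid with 5β-(3-methylbut-2-enyl) group (C6, C7, isopropylidene), H-5α, 2α-OSi(t-Bu)Me2 | CC(C)(C)[Si](c1ccccc1)(c1ccccc1)OCC[C@H](C)CC[C@@H](C(=O)O)[C@@]2(C)C[C@@H](O[Si](C)(C)C(C)(C)C)CC(C)(C)[C@@H]2CC=C(C)C | intermediate
24 | C8 methyl ketone (acetyl on C9), otherwise as 23 | CC(C)(C)[Si](c1ccccc1)(c1ccccc1)OCC[C@H](C)CC[C@@H](C(C)=O)[C@@]2(C)C[C@@H](O[Si](C)(C)C(C)(C)C)CC(C)(C)[C@@H]2CC=C(C)C | intermediate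
25 | oxetane with C8–C7 and O–CMe2 bonds, cis-fused to ring B; configuration at C7 and C8 immaterial (not isolated) | CC(C)(C)[Si](c1ccccc1)(c1ccccc1)OCC[C@H](C)CC[C@H]2C3(C)OC(C)(C)C3C[C@H]3C(C)(C)C[C@H](O[Si](C)(C)C(C)(C)C)C[C@]23C | intermediate
26 | (13R)-2α-(tert-butyldimethylsilyloxy)-15-(tert-butyldiphenylsilyloxy)labd-7-ene | CC(C)(C)[Si](c1ccccc1)(c1ccccc1)OCC[C@H](C)CC[C@H]2C(C)=CC[C@H]3C(C)(C)C[C@H](O[Si](C)(C)C(C)(C)C)C[C@]23C | intermediate
27 | (13R)-labd-7-ene-2α,15-diol | OCC[C@H](C)CC[C@H]1C(C)=CC[C@H]2C(C)(C)C[C@H](O)C[C@]12C | intermediate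
28 | (E)-ferulic acid | COc1cc(/C=C/C(=O)O)ccc1O | starting material
29 | (13R)-2α-hydroxylabd-7-en-15-yl (E)-ferulate, (2S,5S,9S,10S,13R) | COc1cc(/C=C/C(=O)OCC[C@H](C)CC[C@H]2C(C)=CC[C@H]3C(C)(C)C[C@H](O)C[C@]23C)ccc1O | target

**Count**
Total steps: 18. Longest linear sequence: 14 (steps 1–5 and 10–18).

**Steps most likely to fail**
Step 16 (labelled step). What may go wrong: the activated ketone reacts with the olefin along a carbonyl-ene or Prins channel instead of forming and cleaving the oxetane, or the Lewis acid epimerises C9 or removes the C2 silyl ether. The fallback uses known chemistry, sets out from ketone 24 and comes back at 26. Wittig methylenation (Ph3PCH3Br, KOt-Bu, toluene, 80 °C) turns the C8 ketone into the isopropenyl group of diene F1. Ring-closing olefin metathesis with the second-generation Grubbs catalyst RuCl2(H2IMes)(PCy3)(=CHPh) (CH2Cl2, 40 °C) then joins C7 and C8 with loss of 2-methylpropene.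

Step 11. What may go wrong: erosion of the ketene acetal geometry or leakage through a boat transition state gives the C9 epimer, or the hindered terminus reacts too slowly and the ketene acetal decomposes. The fallback sets out from alcohol 7 and aldehyde 10 (step 7 stopped after the Me2S reduction) and comes back at 18. Takai iodo-olefination of 10 (CrCl2, CHI3, THF) gives (E)-alkenyl iodide F2. Copper-catalysed C–O coupling with 7 (CuI, 3,4,7,8-tetramethyl-1,10-phenanthroline, Cs2CO3, toluene, 110 °C) gives allyl vinyl ether F3, whose geometry is fixed by the iodide and not by an enolisation. On continued heating F3 should undergo the Claisen rearrangement to aldehyde F4. Pinnick oxidation (NaClO2, NaH2PO4, 2-methylbut-2-ene) gives acid F5, and 1 M HCl in THF removes the triethylsilyl group to give 18.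

Step 12. What may go wrong: intermolecular esterification or elimination of the activated 2β-alcohol outruns closure of the strained bridged lactone. The fallback sets out from 18 and comes back at 20. Oxidation of the C2 alcohol with Dess–Martin periodinane gives keto acid F6. Reduction with SmI2/H2O/Et3N in THF (electron-transfer reduction under thermodynamic control) should then deliver the equatorial 2α-alcohol 20.

Further compounds
F1 | step 16 | diene: 24 with the C8 ketone replaced by isopropenyl (C8(CH3)=CH2) | CC(C)(C)[Si](c1ccccc1)(c1ccccc1)OCC[C@H](C)CC[C@@H](C(C)=C)[C@@]2(C)C[C@@H](O[Si](C)(C)C(C)(C)C)CC(C)(C)[C@@H]2CC=C(C)C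
F2 | step 11 | (E)-alkenyl iodide, tert-butyl{[(3R,6E)-7-iodo-3-methylhept-6-en-1-yl]oxy}diphenylsilane | CC(C)(C)[Si](OCC[C@H](C)CC/C=C/I)(c1ccccc1)c1ccccc1
F3 | step 11 | (E)-allyl vinyl ether of 7 (C11 chain trans to the allylic oxygen) | CC[Si](CC)(CC)O[C@H]1CC(C)=C(CO/C=C/CC[C@@H](C)CCO[Si](c2ccccc2)(c2ccccc2)C(C)(C)C)C(C)(C)C1
F4 | step 11 | rearranged aldehyde: as 17 with CHO at C8 | CC(C)(C)[Si](c1ccccc1)(c1ccccc1)OCC[C@H](C)CC[C@@H](C=O)[C@@]2(C)C[C@H](O[Si](CC)(CC)CC)CC(C)(C)C2=C
F5 | step 11 | 2β-(triethylsilyloxy) acid: as 18 with 2β-OSiEt3 | CC(C)(C)[Si](c1ccccc1)(c1ccccc1)OCC[C@H](C)CC[C@@H](C(=O)O)[C@@]2(C)C[C@H](O[Si](CC)(CC)CC)CC(C)(C)C2=C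
F6 | step 12 | 2-oxo acid: as 18 with a ketone at C2 | CC(C)(C)[Si](c1ccccc1)(c1ccccc1)OCC[C@H](C)CC[C@@H](C(=O)O)[C@@]2(C)CC(=O)CC(C)(C)C2=C
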